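The cyclohexenone ring (C1, C10–C14, briarane numbering) contains a tertiary α-acyloxy ketone, C11(CH3)(O)–C12(=O): the retron of an α-ketol shift. The ring is therefore made one carbon short, as a cyclopentenone assembled from 3-methylcyclopentenone by asymmetric conjugate addition and aldol reaction. Addition of an acetyl anion equivalent to C12 gives a 1-acetylcyclopent-2-enol; its alkoxide shifts C10 from C12 to the acetyl carbon, which in one operation inserts C11 with methyl and oxygen, enlarges the ring to the conjugated six-membered enone and sets C11 by relay from C10. A Horner–Wadsworth–Emmons macrocyclization and an intramolecular Reformatsky lactonization then complete the skeleton.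

Key step: step 8

Numbering: briarane locants are used throughout (C1 quaternary ring-fusion carbon with CH3-15; C2/C3 epoxide; C5=C16 methylidene; C6 CHCl; C7–O–C19(=O)–C17(CH3-18)–C8 lactone; C9 glycolate carbinol; C10 ring-fusion CH; C11 acetoxy carbon with CH3-20; C12 ketone; C13=C14). PMB = 4-methoxybenzyl, TES = triethylsilyl, TMS = trimethylsilyl, TBS = tert-butyldimethylsilyl.

Assumption: the enantiomers of the chiral ligands named follow the usual sense of induction for the closest model substrates (the antipode is used if the sense is opposite), and compounds 10 and 24 are taken as purchasable.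

Step 1
Reactants: 1 3-chloro-2-(chloromethyl)prop-1-ene; 2 4-methoxybenzyl alcohol
Product: 3 1-({[2-(chloromethyl)prop-2-en-1-yl]oxy}methyl)-4-methoxybenzene
Conditions: NaH, THF/DMF, 0 °C; then 1 (3 equiv), Bu4NI (cat.), 0 → 23 °C
Reagents that add atoms: none
Why: Williamson etherification with an excess of the symmetrical bis-allylic chloride should give the mono-ether.

Step 2
Reactants: 3 mono-PMB ether; 4 ethynylmagnesium bromide
Product: 5 1-methoxy-4-{[(2-methylidenepent-4-yn-1-yl)oxy]methyl}benzene
Conditions: CuBr·SMe2 (10 mol%), THF, 0 → 40 °C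
Reagents that add atoms: none
Why: Copper-catalysed allyl–alkynyl coupling; both allylic termini are CH2, so SN2 and SN2' attack give the same skipped enyne (C2–C6 and C16).

Step 3
Reactants: 5 skipped enyne; 6 3-methylcyclopent-2-en-1-one
Product: 9 trimethylsilyl enol ether (C12–OTMS and C10=C12) of 3-methyl-3-[(1E)-5-(PMB-oxymethyl)hexa-1,5-dienyl]cyclopentanone with C1 as in 36, via alkenylalane 7 (not isolated), via aluminium enolate 8 (not isolated)
Conditions: DIBAL-H, hexane, 50 °C; then 6, CuTC (10 mol%), (R,R)-SimplePhos phosphinamine ligand (11 mol%), Et2O, −30 °C; then TMSOTf, −30 → 0 °C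
Reagents that add atoms: trimethylsilyl trifluoromethanesulfonate, C[Si](C)(C)OS(=O)(=O)C(F)(F)F
Why: syn-Hydroalumination gives the (E)-alkenylalane, copper-catalysed asymmetric conjugate addition sets the C1 quaternary centre under ligand control and installs the E-C2=C3 arm, and silylation of the aluminium enolate fixes the otherwise inaccessible C10 enol regiochemistry.

Step 4
Reactants: 9 silyl enol ether; 10 [(4-methoxybenzyl)oxy]acetaldehyde
Product: 12 β-hydroxy ketone (cyclopentanone with C10–C9H(OH)–C8H2OPMB; C1 and C9 and C10 as in 36), via O-silyl aldol adduct 11 (not isolated)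
Conditions: [Cu((S,S)-Ph-pybox)](SbF6)2 (10 mol%), CH2Cl2, −78 °C; then 1 M HCl, THF, 0 °C
Reagents that add atoms: none
Why: Catalytic asymmetric Mukaiyama aldol addition, in which the Cu(II)–pybox chelate of the α-alkoxy aldehyde exposes one aldehyde face (sets C9) and its open transition state gives the syn adduct (sets C10); the enol silane has little facial bias of its own (CH3 versus alkenyl on C1), so the catalyst should decide.

Step 5
Reactants: 12 β-hydroxy ketone
Product: 13 C9 triethylsilyl ether of 12
Conditions: TESCl, imidazole, DMF, 0 °C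
Reagents that add atoms: chlorotriethylsilane, CC[Si](Cl)(CC)CC
Why: Silylation of the secondary alcohol blocks retro-aldol cleavage and β-elimination in the following base steps.

Step 6
Reactants: 13 silyl ether
Product: 15 cyclopentenone (C12=O, C13=C14; 4-methyl-4-alkenyl-5-[1-(TES-oxy)-2-(PMB-oxy)ethyl]cyclopent-2-enone), via silyl enol ether 14 (not isolated)
Conditions: LDA, TMSCl, THF, −78 °C; then Pd(OAc)2, MeCN, 23 °C
Reagents that add atoms: none
Why: Saegusa–Ito oxidation: kinetic deprotonation at the unhindered C13 methylene, silylation and Pd(II)-mediated dehydrosilylation should introduce C13=C14 without touching the C10 stereocentre.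

Step 7
Reactants: 15 cyclopentenone; 16 ethyl vinyl ether
Product: 19 1-acetylcyclopent-2-en-1-ol (C12 carbinol carrying the acetyl group C11/C20; C12–OH cis to the C9 side chain), via 1-ethoxyvinyllithium 17 (not isolated), via enol ether carbinol 18 (not isolated)
Conditions: t-BuLi, THF, −78 → 0 °C (lithiation of 16); 15, −78 °C; sat. NH4Cl; then oxalic acid (cat.), wet SiO2, CH2Cl2, 0 °C
Reagents that add atoms: water, O
Why: 1,2-Addition of the acetyl anion equivalent to the enone carbonyl anti to the bulky C10 substituent sets C12, and mild hydrolysis of the enol ether unveils the methyl ketone.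

Step 8
Reactants: 19 1-acetylcyclopent-2-en-1-ol
Product: 21 ring-expanded C11 acetate (6-acetoxy-4,6-dimethyl-4-alkenyl-5-[1-(TES-oxy)-2-(PMB-oxy)ethyl]cyclohex-2-enone; C1 and C9–C11 as in 36), via rearranged potassium alkoxide 20 (not isolated)
Conditions: KH, 18-crown-6, THF, 0 → 23 °C; then Ac2O, 0 °C
Reagents that add atoms: acetic anhydride, CC(=O)OC(C)=O
Why: Deprotonation of the tertiary alcohol gives the potassium alkoxide, whose C12–C10 ring bond migrates to the acetyl carbonyl carbon (C11) while C12 becomes the ketone (α-ketol or acyloin rearrangement, the reaction type of the D-homoannulation of 17-hydroxy-20-keto steroids), and the new tertiary alkoxide is trapped by Ac2O as the acetate. The six-membered ring arises by a 1,2-shift that enlarges the cyclopentene by one carbon (C11), not by a cyclization, so no closure mode applies. C11 is set by relay from C10 through C12: in the crown-complexed potassium alkoxide the C–O(−) and C=O dipoles are anti, C10 migrates with retention to the carbonyl face that this conformer exposes, and the new C11–O bond should end up cis to H-10. The step needs migration of C10 and not of the vinylic carbon C13; only C10 migration puts the new C12 ketone into conjugation with C13=C14, and since the shift is reversible the conjugated cyclohexenone is the thermodynamic sink, helped by relief of cyclopentene strain. The product ketone has no α-hydrogen, so the alkoxide cannot epimerize or condense before it is acylated.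

Step 9
Reactants: 21 bis-PMB ether
Product: 22 C6,C8-diol
Conditions: DDQ, CH2Cl2/pH 7 buffer, 0 °C
Reagents that add atoms: none
Why: Oxidative cleavage of both p-methoxybenzyl ethers by DDQ should leave the silyl ether, acetate and enone untouched.

Step 10
Reactants: 22 diol
Product: 23 dialdehyde (C6 enal and C8 α-silyloxy aldehyde)
Conditions: Dess–Martin periodinane, NaHCO3, CH2Cl2, 0 → 23 °C
Reagents that add atoms: none
Why: Dess–Martin oxidation of both primary alcohols under buffered, non-epimerizing conditions.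

Step 11
Reactants: 23 dialdehyde; 24 dimethyl (diazomethyl)phosphonate
Product: 25 β-ketophosphonate (C8 ketone, C7H2–P(O)(OMe)2) still carrying the C6 enal
Conditions: SnCl2 (20 mol%), CH2Cl2, 23 °C
Reagents that add atoms: none
Why: Roskamp reaction: Lewis-acid-catalysed addition of the diazophosphonate to the saturated, more electrophilic C8 aldehyde and 1,2-hydride shift with loss of N2, whereas the conjugated C6 enal and the ketone are poor acceptors.

Step 12
Reactants: 25 β-ketophosphonate enal
Product: 26 bicyclic dienone (ten-membered ring closed at C6=C7; C8 ketone; E-C2=C3 and E-C6=C7)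
Conditions: LiCl, i-Pr2NEt, MeCN, 1 mM (syringe pump), 23 °C
Reagents that add atoms: none
Why: Intramolecular Horner–Wadsworth–Emmons olefination under high dilution closes the ten-membered carbocycle, and the stabilized phosphonate anion should give the E-enone.

Step 13
Reactants: 26 dienone macrocycle
Product: 27 2,3-epoxide (2R,3R as in 36)
Conditions: D-fructose-derived Shi ketone (30 mol%), Oxone, K2CO3, Bu4NHSO4, MeCN/DMM/aq. buffer (pH 10.5), 0 °C
Reagents that add atoms: potassium peroxymonosulfate (Oxone), [K+].[O-]S(=O)(=O)OO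
Why: Shi epoxidation: the chiral dioxirane attacks the only electron-rich alkene (all others are conjugated to carbonyl groups), and this ketone enantiomer is the one that gives (R,R)-epoxides from trans-disubstituted alkenes.

Step 14
Reactants: 27 mono-epoxide
Product: 28 2,3:6,7-bis-epoxide (trans-α,β-epoxy ketone, 6R,7S)
Conditions: La(O-i-Pr)3 (10 mol%), (R)-BINOL, Ph3As=O, t-BuOOH, 4 Å MS, THF, 23 °C
Reagents that add atoms: tert-butyl hydroperoxide, CC(C)(C)OO
Why: Nucleophilic (Weitz–Scheffer-type) epoxidation by conjugate addition of the peroxide to C6 and ring closure gives the trans-epoxy ketone with the face chosen by the La–(R)-BINOL complex, while the cyclic s-trans enone with its neopentyl β-carbon should not react.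

Step 15
Reactants: 28 bis-epoxide
Product: 29 anti-chlorohydrin (C6–Cl, C7–OH; α-hydroxy ketone)
Conditions: LiCl, AcOH, THF, 0 → 23 °C
Reagents that add atoms: lithium chloride, [Li+].[Cl-]
Why: Regioselective SN2 opening of the α,β-epoxy ketone by chloride at C6 (β to the carbonyl and allylic) with inversion sets the C6 chloride anti to the C7 oxygen, whereas the hindered, unactivated 2,3-epoxide should open much more slowly.

Step 16
Reactants: 29 chlorohydrin; 30 2-bromopropanoyl bromide
Product: 31 C7 2-bromopropanoate (mixture of epimers at the bromine-bearing carbon)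
Conditions: pyridine, CH2Cl2, −20 °C
Reagents that add atoms: none
Why: O-Acylation of the only free hydroxyl installs C17–C19 on the C7 oxygen.

Step 17
Reactants: 31 bromo ester
Product: 32 γ-lactone with free C8–OH and C9–OTES (C7, C8 and C17 as in 36)
Conditions: SmI2 (2.2 equiv), THF, −78 °C; sat. NH4Cl
Reagents that add atoms: none
Why: Samarium(II)-mediated intramolecular Reformatsky reaction, in which the samarium enolate adds to the neighbouring C8 ketone through a five-membered ring on the face syn to the C7–O bond with C9 staying anti to C6 (trans-fused lactone, sets C8), and C17 takes the methyl-trans-to-C9 arrangement that is also the thermodynamic one at this epimerizable centre.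

Step 18
Reactants: 32 silyl ether
Product: 33 C8,C9-diol lactone
Conditions: HF·pyridine, pyridine, THF, 0 °C
Reagents that add atoms: none
Why: Buffered fluoride cleavage of the secondary triethylsilyl ether should spare the lactone, epoxide, acetate and allylic chloride.

Step 19
Reactants: 33 diol; 34 {[tert-butyl(dimethyl)silyl]oxy}acetic acid
Product: 35 C9 (TBS-oxy)acetate
Conditions: EDC·HCl, DMAP, CH2Cl2, 0 → 23 °C
Reagents that add atoms: none
Why: Steglich esterification acylates the secondary C9 alcohol selectively because the tertiary C8 alcohol is too hindered to react.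

Step 20
Reactants: 35 silyl-protected glycolate
Product: 36 CNP0278742.1
Conditions: HF·pyridine, pyridine, THF, 0 → 23 °C
Reagents that add atoms: none
Why: Fluoride cleavage of the primary silyl ether frees the glycolate hydroxyl under conditions the epoxide, esters and allylic chloride should tolerate.

Compound list
1 | 3-chloro-2-(chloromethyl)prop-1-ene | C=C(CCl)CCl | starting material
2 | 4-methoxybenzyl alcohol | COc1ccc(CO)cc1 | starting material
3 | 1-({[2-(chloromethyl)prop-2-en-1-yl]oxy}methyl)-4-methoxybenzene | C=C(CCl)COCc1ccc(OC)cc1 | intermediate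
4 | ethynylmagnesium bromide | C#C[Mg]Br | starting material
5 | 1-methoxy-4-{[(2-methylidenepent-4-yn-1-yl)oxy]methyl}benzene | C#CCC(=C)COCc1ccc(OC)cc1 | intermediate
6 | 3-methylcyclopent-2-en-1-one | CC1=CC(=O)CC1 | starting material
7 | diisobutyl[(1E)-5-(PMB-oxymethyl)hexa-1,5-dien-1-yl]alumane | CC(C)C[Al](CC(C)C)/C=C/CC(=C)COCc1ccc(OC)cc1 | intermediate
8 | diisobutylaluminium enolate (O–C12=C10) of (3S)-3-methyl-3-[(1E)-5-(PMB-oxymethyl)hexa-1,5-dienyl]cyclopentanone | C=C(COCc1ccc(OC)cc1)C/C=C/[C@@]2(C)CCC(O[Al](CC(C)C)CC(C)C)=C2 | intermediate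
9 | trimethylsilyl enol ether (C12–OTMS, C10=C12) of the same ketone; C1 as in 36 | C=C(COCc1ccc(OC)cc1)C/C=C/[C@@]2(C)CCC(O[Si](C)(C)C)=C2 | intermediate
10 | [(4-methoxybenzyl)oxy]acetaldehyde | O=CCOCc1ccc(OC)cc1 | starting material
11 | O-trimethylsilyl aldol adduct (C9–OTMS) | C=C(COCc1ccc(OC)cc1)C/C=C/[C@@]2(C)CCC(=O)[C@@H]2[C@H](O[Si](C)(C)C)COCc1ccc(OC)cc1 | intermediate
12 | β-hydroxy ketone: cyclopentanone bearing C1(CH3)(alkenyl) and C10–C9H(OH)–C8H2OPMB; syn aldol, C1/C9/C10 as in 36 | C=C(COCc1ccc(OC)cc1)C/C=C/[C@@]2(C)CCC(=O)[C@@H]2[C@H](O)COCc1ccc(OC)cc1 | intermediate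
13 | C9 triethylsilyl ether of 12 | C=C(COCc1ccc(OC)cc1)C/C=C/[C@@]2(C)CCC(=O)[C@@H]2[C@H](O[Si](CC)(CC)CC)COCc1ccc(OC)cc1 | intermediate
14 | kinetic trimethylsilyl enol ether (C12–OTMS, C12=C13) of 13 | C=C(COCc1ccc(OC)cc1)C/C=C/[C@@]2(C)CC=C(O[Si](C)(C)C)[C@@H]2[C@H](O[Si](CC)(CC)CC)COCc1ccc(OC)cc1 | intermediate
15 | cyclopent-2-enone (C12=O, C13=C14) with C1(CH3)(alkenyl) and C10 side chain | C=C(COCc1ccc(OC)cc1)C/C=C/[C@@]2(C)C=CC(=O)[C@@H]2[C@H](O[Si](CC)(CC)CC)COCc1ccc(OC)cc1 | intermediate
16 | ethyl vinyl ether | C=COCC | starting material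
17 | 1-ethoxyvinyllithium | [Li]C(=C)OCC | intermediate
18 | 1-(1-ethoxyvinyl)cyclopent-2-en-1-ol adduct (C12–OH cis to the C9 chain) | C=C(COCc1ccc(OC)cc1)C/C=C/[C@@]2(C)C=C[C@@](O)(C(=C)OCC)[C@@H]2[C@H](O[Si](CC)(CC)CC)COCc1ccc(OC)cc1 | intermediate
19 | 1-acetylcyclopent-2-en-1-ol (C12 carbinol with acetyl C11/C20; OH cis to the C9 chain) | C=C(COCc1ccc(OC)cc1)C/C=C/[C@@]2(C)C=C[C@@](O)(C(C)=O)[C@@H]2[C@H](O[Si](CC)(CC)CC)COCc1ccc(OC)cc1 | intermediate
20 | potassium alkoxide of the ring-expanded 6-hydroxy-6-methylcyclohex-2-enone (C11–O(−) cis to H-10) | C=C(COCc1ccc(OC)cc1)C/C=C/[C@@]2(C)C=CC(=O)[C@@](C)([O-])[C@@H]2[C@H](O[Si](CC)(CC)CC)COCc1ccc(OC)cc1.[K+] | intermediate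
21 | C11 acetate: 6-acetoxy-4,6-dimethylcyclohex-2-enone with the C1 alkenyl arm and C10 side chain; C1, C9, C10, C11 as in 36 | C=C(COCc1ccc(OC)cc1)C/C=C/[C@@]2(C)C=CC(=O)[C@@](C)(OC(C)=O)[C@@H]2[C@H](O[Si](CC)(CC)CC)COCc1ccc(OC)cc1 | intermediate
22 | C6,C8-diol from 21 | C=C(CO)C/C=C/[C@@]2(C)C=CC(=O)[C@@](C)(OC(C)=O)[C@@H]2[C@H](O[Si](CC)(CC)CC)CO | intermediate
23 | dialdehyde (C6 2-substituted acrolein; C8 α-TES-oxy aldehyde) | C=C(C=O)C/C=C/[C@@]2(C)C=CC(=O)[C@@](C)(OC(C)=O)[C@@H]2[C@H](O[Si](CC)(CC)CC)C=O | intermediate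
24 | dimethyl (diazomethyl)phosphonate | COP(=O)(C=[N+]=[N-])OC | starting material
25 | β-ketophosphonate (C8=O, C7H2P(O)(OMe)2) with C6 enal | C=C(C=O)C/C=C/[C@@]2(C)C=CC(=O)[C@@](C)(OC(C)=O)[C@@H]2[C@H](O[Si](CC)(CC)CC)C(=O)CP(=O)(OC)OC | intermediate
26 | bicyclic dienone: ten-membered ring with E-C2=C3, C5=C16, E-C6=C7, C8=O, fused to the acetoxy-cyclohexenone | C=C1C/C=C/[C@@]2(C)C=CC(=O)[C@@](C)(OC(C)=O)[C@@H]2[C@H](O[Si](CC)(CC)CC)C(=O)/C=C/1 | intermediate
27 | (2R,3R)-2,3-epoxide of 26 | C=C1C[C@H]2O[C@@H]2[C@@]2(C)C=CC(=O)[C@@](C)(OC(C)=O)[C@@H]2[C@H](O[Si](CC)(CC)CC)C(=O)/C=C/1 | intermediate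
28 | 2,3:6,7-bis-epoxide (trans-6,7-epoxy-8-ketone, 6R,7S) | C=C1C[C@H]2O[C@@H]2[C@@]2(C)C=CC(=O)[C@@](C)(OC(C)=O)[C@@H]2[C@H](O[Si](CC)(CC)CC)C(=O)[C@H]3O[C@H]13 | intermediate
29 | 6-chloro-7-hydroxy-8-ketone (anti chlorohydrin; C6 and C7 as in 36) | C=C1C[C@H]2O[C@@H]2[C@@]2(C)C=CC(=O)[C@@](C)(OC(C)=O)[C@@H]2[C@H](O[Si](CC)(CC)CC)C(=O)[C@@H](O)[C@H]1Cl | intermediate
30 | 2-bromopropanoyl bromide | CC(Br)C(=O)Br | starting material
31 | C7 2-bromopropanoate of 29 (epimers at CHBr) | C=C1C[C@H]2O[C@@H]2[C@@]2(C)C=CC(=O)[C@@](C)(OC(C)=O)[C@@H]2[C@H](O[Si](CC)(CC)CC)C(=O)[C@@H](OC(=O)C(C)Br)[C@H]1Cl | intermediate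
32 | 9-O-TES lactone: complete briarane skeleton with 8-OH and 17-CH3 as in 36 | C=C1C[C@H]2O[C@@H]2[C@@]2(C)C=CC(=O)[C@@](C)(OC(C)=O)[C@@H]2[C@H](O[Si](CC)(CC)CC)[C@]2(O)[C@@H](C)C(=O)O[C@H]2[C@H]1Cl | intermediate
33 | 8,9-diol lactone (9-deacyl target) | C=C1C[C@H]2O[C@@H]2[C@@]2(C)C=CC(=O)[C@@](C)(OC(C)=O)[C@@H]2[C@H](O)[C@]2(O)[C@@H](C)C(=O)O[C@H]2[C@H]1Cl | intermediate
34 | {[tert-butyl(dimethyl)silyl]oxy}acetic acid | CC(C)(C)[Si](C)(C)OCC(=O)O | starting material
35 | 9-O-[(TBS-oxy)acetyl] derivative of 33 | C=C1C[C@H]2O[C@@H]2[C@@]2(C)C=CC(=O)[C@@](C)(OC(C)=O)[C@@H]2[C@H](OC(=O)CO[Si](C)(C)C(C)(C)C)[C@]2(O)[C@@H](C)C(=O)O[C@H]2[C@H]1Cl | intermediate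
36 | CNP0278742.1: (1S,2R,3R,6S,7R,8R,9S,10S,11S,17R)-11-acetoxy-6-chloro-2,3-epoxy-8-hydroxy-9-(hydroxyacetoxy)-12-oxobriara-5(16),13-dien-19,7-olide | C=C1C[C@H]2O[C@@H]2[C@@]2(C)C=CC(=O)[C@@](C)(OC(C)=O)[C@@H]2[C@H](OC(=O)CO)[C@]2(O)[C@@H](C)C(=O)O[C@H]2[C@H]1Cl | target

Total step count: 20. Longest linear sequence: 20 steps (1 → 36).

Steps most likely to fail

Step 12 (macrocyclization). Oligomerization may outrun closure of the strained ten-membered dienone, or the base may move the C5 methylidene of the skipped enal into conjugation before the ring closes. The fallback sets out from dialdehyde 23 and closes the same bond stepwise through a less strained sp3 intermediate. The saturated aldehyde of 23 is homologated chemoselectively with trimethylsilyldiazomethane (C–H insertion, desilylation on work-up) to the methyl ketone F1. Soft enolization on the methyl side with Bu2BOTf/i-Pr2NEt and intramolecular boron aldol addition onto the enal under high dilution should give the macrocyclic β-hydroxy ketone F2. Mesylation and DBU elimination then give the E-enone, and the route is rejoined at 26.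

Step 4 (aldol). Addition at the neopentyl enol carbon may be slow, so that protodesilylation of 9 competes, and facial discrimination at C10 may be poor. The fallback sets out from 9 and replaces C–C bond formation under catalyst control by acylation and stereoselective reduction. MeLi cleaves the enol silane to the lithium enolate, and C-acylation with 1-{[(4-methoxybenzyl)oxy]acetyl}benzotriazole gives the 2-acylcyclopentanone F3, in which C10 is stereolabile. Ru–TsDPEN asymmetric transfer hydrogenation (HCO2H/Et3N) with dynamic kinetic resolution reduces the activated α-alkoxy ketone and should fix C9 and C10 together, which rejoins the route at 12.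

Step 17 (lactone formation). Single-electron reduction of the α-acyloxy ketone (loss of the C7 oxygen) may compete with enolate formation, or the tethered enolate may add to the wrong carbonyl face. The fallback sets out from chlorohydrin 29 and avoids both SmI2 and the tether. Preformed BrZnCH(CH3)CO2Et (from ethyl 2-bromopropanoate and zinc; the first equivalent forms the C7 zinc alkoxide) adds to the C8 ketone under chelation control (attack anti to C6) to give the dihydroxy ester F4. PPTS-catalysed lactonization onto the C7 hydroxyl with DBU equilibration at C17 rejoins the route at 32.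

Further compounds
F1 | step 12 | methyl ketone–enal (C8 acetyl in place of the C8 aldehyde of 23) | C=C(C=O)C/C=C/[C@@]2(C)C=CC(=O)[C@@](C)(OC(C)=O)[C@@H]2[C@H](O[Si](CC)(CC)CC)C(C)=O
F2 | step 12 | macrocyclic β-hydroxy ketone (C6–OH, C7H2, C8=O; C6 epimers) | C=C1C/C=C/[C@@]2(C)C=CC(=O)[C@@](C)(OC(C)=O)[C@@H]2[C@H](O[Si](CC)(CC)CC)C(=O)CC1O
F3 | step 4 | 2-[(PMB-oxy)acetyl]cyclopentanone (C9 ketone; C10 stereolabile) | C=C(COCc1ccc(OC)cc1)C/C=C/[C@@]2(C)CCC(=O)C2C(=O)COCc1ccc(OC)cc1
F4 | step 17 | ethyl 2-(8-hydroxy…)propanoate: C7,C8-dihydroxy ester before lactonization (C17 epimers) | C=C1C[C@H]2O[C@@H]2[C@@]2(C)C=CC(=O)[C@@](C)(OC(C)=O)[C@@H]2[C@H](O[Si](CC)(CC)CC)[C@](O)(C(C)C(=O)OCC)[C@@H](O)[C@H]1Cl
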